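## The problem

Carbons are numbered C1 to C22 along the linear notation of the target, oxygens not counted: C1 to C3 isopropenyl (C1 = CH2, C3 = CH3), C4, C5, quaternary C6, ketone C7, C8, C9, ketone C10, quaternary C11, C12, C13 (methyl C14), C15, benzylic C16, and C17 to C22 for hydroquinone ring A (OH on C18 and C21). Ring B is C6 to C11.

- Target 31 is a compact pentacycle. Ring A is fused through a five-membered ring (C6, C16, C17, C22, C11) to the cyclohexane-1,4-dione ring B. Two bicyclo[3.2.1]octane units share C6: one is closed by the C12–C13=C15 bridge between C11 and C16, the other by the C5–C4 bridge between C6 and C8.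
- C6 and C11 are adjacent quaternary carbons. C6 is the only stereocentre that needs an external source of chirality.
- C11 can only be cis to C6 within the benzo-fused five-membered ring. C16 and C8 are bridgeheads whose configuration follows from ring closure. C4 (isopropenyl exo, on the C7 side) is the one centre left to kinetic control.
- The free hydroquinone oxidises in air, and the isopropenyl and C13=C15 alkenes do not tolerate strong protic or Lewis acids. The 1,4-dione has two nearly equivalent enolisable positions (C8 and C9). Prenylated cyclohexadienone intermediates undergo [3,3] shifts when heated.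
- The enabling feature is that ring B is a dearomatised hydroquinone: C7 and C10 carry para oxygens, C11 is bonded to aryl carbon C22, and C6 carries both the prenyl-derived chain and the benzylic C16. C6–C16 can therefore be made by ortho C-alkylation of a biaryl phenol, and the configuration of the biaryl axis can be handed on to C6.

## Retrosynthesis

**31 to 29 (two O–CH3 bonds).** Ring A is carried as its dimethyl ether because methyl ethers survive organolithium, palladium, quinone-oxidant, Lewis-acid, zinc and manganese chemistry. They are removed by oxidation to quinone 30 and reduction, which avoids boron or aluminium halides that would attack the two alkenes. The forward step must oxidise only the electron-rich arene.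

**29 to 28 to 27 (C4–C8).** The isopropenylcyclopentane is closed last. A thermal or Lewis-acid ene reaction of the prenyl group with enedione 27 would be redox-neutral, but a concerted ene must pass a methyl hydrogen to C9 and so places the isopropenyl group cis to C9, the wrong C4 epimer. A 5-exo cyclisation of the C8 radical through a chair transition state gives the exo isomer, and divalent copper turns the tertiary radical into the isopropenyl group. The precursor is therefore the saturated dione 28, made from 27 with zinc. This bond must follow closure of the C15–C16 bridge, because an exo isopropenyl group lies next to C16 and would compete for the C16 cation. The forward step asks for enolisation of C7 toward C8 and not of C10 toward C9.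

**27 to 26 to 25 (C15–C16).** The bridge is closed by attack of a (Z)-vinylsilane on a C16 benzylic cation.
- Addition of a vinyl metal to a C16 ketone would leave a tertiary bridgehead alcohol that cannot be ionised and is hard to remove.
- A plain methallyl terminator would give a tertiary cation that loses a proton in three directions.
- The silane fixes the alkene at C13=C15 and delivers C16–H directly.

The cation comes from acetate 26, made by hydride abstraction from the only benzylic methylene of 25. The cut removes a bridged ring and the C16 stereocentre.

**25 to 17 + 24 (C11–C12).** Alkylation of the α-aryl ketone 17 with allylic bromide 24 creates the second quaternary carbon. Only the cis-fused product is accessible, so C6 controls C11. Bromide 24 is three steps from propargyl alcohol 18 through iodide 20 and silane 23.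

**17 to 16 to 14 (C6–C16, the key cut).** Hydrolysis relates 17 to methyl dienol ether 16. Cutting C6–C16 in 16 returns an aromatic biaryl phenol 14 and removes the quaternary stereocentre and the five-membered ring together. Intermolecular prenylation of a fluorenol-type phenol at C6 would have neither C/O nor facial control. Here O-alkylation is geometrically impossible and the face is fixed by the axis. The forward step needs a configurationally stable axis and temperatures at or below ambient.

**14 to 13 to 12 to 11 to 7 + 10 (C11–C22).** The bromide comes from alcohol 13, phenol aldehyde 12 and MOM-protected aldehyde 11. The tetra-ortho-substituted axis is set by atroposelective Suzuki–Miyaura coupling of boronate 7 with bromo aldehyde 10. The formyl group is both the C16 precursor and an established anchoring group for chiral monophosphine ligands. The MOM group on O7 is removed before any benzylic leaving group exists.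

**7 to 5 to 2 to 1 + 3, and 10 to 8.** Both arenes are functionalised by deprotonation between a bromine and an oxygen substituent. Ring B starts from bromophenol 1, not from a phenol without the bromine, because metalation of the latter next to its methoxy group would go to the unhindered C9. The bromine at C11 defines first the lithiation site (C6, prenylation with 3) and then the boron site. Aldehyde 10 is one step from 8.

## Roads not taken

**Alternative 1:** ring A is built last by alkyne cyclotrimerisation.
- Cut: C17–C22, C18–C19 and C20–C21.
- Forward key step: CpCo(CO)2 or Cp*RuCl(cod) couples the two alkynylboronate arms of diyne A2 with acetylene A3 to give bis-boronate A1. Oxidation of the two C–B bonds then gives the hydroquinone.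
- Merits: the phenol oxygens arrive masked as boronates and are released under mild conditions. No electron-rich arene is carried through the synthesis and no benzylic oxidation is needed. In these respects it is better than the chosen plan.
- Weak points: A2 already contains C6, C11 and C16 and the bridged cyclohexene, with two alkynes on adjacent congested carbons, so the hard part is moved into the precursor. The enedione and prenyl alkenes of A2 are competent partners for cobalt or ruthenium metallacycles. A3 must be used in excess and can trimerise with itself.
- Comparison: the chosen plan buys ring A and C16 as a benzaldehyde, and its key step creates C6 and does not presuppose it.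

**Alternative 2:** amino-acid-catalysed aldol desymmetrisation.
- Cut: the C11=C12 bond of a bicyclic enone.
- Forward key step: a proline-type catalyst cyclises prochiral triketone A5 to the prenyl Wieland–Miescher ketone analogue A4 (Hajos–Parrish–Eder–Sauer–Wiechert reaction), fixing C6.
- Merits: metal-free, cheap, scalable and mechanistically well understood. For setting C6 it is more robust than an atroposelective coupling followed by a stereochemical relay.
- Weak points: A4 has neither ring A, nor the C10 oxygen, nor C14. Ring A would have to be grafted across C11 (the enone β-carbon, to become quaternary) and C16 (an unactivated methylene). C10 would need a late C–H oxidation. Enantioselectivity of this aldol falls as the angular group grows beyond methyl.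
- Comparison: the chosen plan depends on a palladium catalyst with a specialised ligand. In return, both ring-B oxygens, ring A and the C11–C22 and C6–C16 bonds are in place directly after C6 is set.

**Alternative 3:** oxidative radical cyclisation on a C10-ketal.
- Cut: C4–C8 as the last C–C bond, on cage ketone A7 carrying a C10 dioxolane.
- Forward key step: Mn(OAc)3 (trivalent manganese) oxidises the C7 enol, the C8 radical adds to C4, and Cu(OAc)2 (divalent copper) gives the isopropenyl group of A6.
- Merits: this is the same reaction as step 18 of the chosen route. With the dioxolane only C7 can enolise, so its regiochemistry is more secure than that of step 18.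
- Weak points: it is an endgame and not an answer to C6, C11 and C16, since A7 must still be made as one enantiomer.
  - A ketal placed on C10 while C10 is still differentiated blocks the enolate needed to alkylate C11.
  - A ketal placed later must distinguish two ketones that are both flanked by quaternary carbons.
  - It must survive hot acetic acid and costs two steps.
- Comparison: the chosen route adopts the radical closure without the ketal. It accepts the regiochemical risk and sets against it a shorter sequence and a fallback through a separable silyl enol ether.

Key step: step 9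

Remark on the chemistry: 3-bromo-4-methoxyphenol (1) is assumed to be purchasable. The axial descriptor (aS) (P helicity) ranks C10 over C6 and C21 over C17.

Step 1
Reactants: 1 3-bromo-4-methoxyphenol
Product: 2 2-bromo-1-methoxy-4-(methoxymethoxy)benzene
Conditions: MOMCl, i-Pr2NEt, CH2Cl2, 0 °C to rt
Reagents that add atoms: chloromethyl methyl ether, COCCl
Why: Phenol O-alkylation (MOM protection); the acetal later directs ortho-lithiation and survives organolithium and cross-coupling conditions.

Step 2
Reactants: 2 2-bromo-1-methoxy-4-(methoxymethoxy)benzene; 3 prenyl bromide (1-bromo-3-methylbut-2-ene)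
Product: 5 2-bromo-1-methoxy-4-(methoxymethoxy)-3-(3-methylbut-2-en-1-yl)benzene, via aryllithium 4 (not isolated)
Conditions: LiN(i-Pr)2 (LDA), THF, −78 °C; CuBr·SMe2 (10 mol %), 3, −78 to −20 °C
Reagents that add atoms: none
Why: Directed ortho-metalation removes the proton flanked by bromine and the MOM ether (most acidic site; the ortho-bromoaryllithium is stable at −78 °C), and copper-catalysed allylic substitution gives the linear prenyl arene.

Step 3
Reactants: 5 2-bromo-1-methoxy-4-(methoxymethoxy)-3-(3-methylbut-2-en-1-yl)benzene
Product: 7 2-[6-methoxy-3-(methoxymethoxy)-2-(3-methylbut-2-en-1-yl)phenyl]-4,4,5,5-tetramethyl-1,3,2-dioxaborolane, via aryllithium 6 (not isolated)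
Conditions: n-BuLi, THF, −78 °C; i-PrOBpin, −78 °C to rt
Reagents that add atoms: 2-isopropoxy-4,4,5,5-tetramethyl-1,3,2-dioxaborolane, CC(C)OB1OC(C)(C)C(C)(C)O1
Why: Bromine–lithium exchange is faster than any other process at −78 °C and the aryllithium is trapped by the borate ester, placing boron at the future C11 between methoxy and prenyl.

Step 4
Reactants: 8 1-bromo-2,5-dimethoxybenzene
Product: 10 2-bromo-3,6-dimethoxybenzaldehyde, via aryllithium 9 (not isolated)
Conditions: LiN(i-Pr)2 (LDA), THF, −78 °C; DMF; aq. NH4Cl
Reagents that add atoms: N,N-dimethylformamide, CN(C)C=O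
Why: Directed ortho-lithiation at the proton between bromine and methoxy, then formylation; the aldehyde carbon becomes C16.

Step 5
Reactants: 7 arylboronate; 10 2-bromo-3,6-dimethoxybenzaldehyde
Product: 11 (aS)-3,6,6'-trimethoxy-3'-(methoxymethoxy)-2'-(3-methylbut-2-en-1-yl)-[1,1'-biphenyl]-2-carbaldehyde
Conditions: Pd(OAc)2 (5 mol %), enantiopure P-chiral monophosphine (BaryPhos type, 10 mol %), K3PO4, toluene/H2O, 70 °C
Reagents that add atoms: none
Why: Atroposelective Suzuki–Miyaura coupling of an ortho-formyl aryl bromide with a 2,6-disubstituted arylboron reagent is an established route to tetra-ortho-substituted biaryls; four ortho substituents make the axis configurationally stable, and the ligand antipode is chosen in a pilot run to give the (aS) axis.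

Step 6
Reactants: 11 MOM-protected biaryl aldehyde
Product: 12 (aS)-3'-hydroxy-3,6,6'-trimethoxy-2'-(3-methylbut-2-en-1-yl)-[1,1'-biphenyl]-2-carbaldehyde
Conditions: NaHSO4·SiO2, CH2Cl2, rt
Reagents that add atoms: none
Why: Mild heterogeneous acid cleaves the phenolic MOM acetal without protonating the prenyl alkene, so no chroman should form; the axis is untouched.

Step 7
Reactants: 12 phenol aldehyde
Product: 13 (aS)-2'-(hydroxymethyl)-3',6,6'-trimethoxy-2-(3-methylbut-2-en-1-yl)-[1,1'-biphenyl]-3-ol
Conditions: NaBH4, MeOH/THF, 0 °C
Reagents that add atoms: none
Why: Chemoselective borohydride reduction of the aryl aldehyde to the benzylic alcohol.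

Step 8
Reactants: 13 phenol benzylic alcohol
Product: 14 (aS)-2'-(bromomethyl)-3',6,6'-trimethoxy-2-(3-methylbut-2-en-1-yl)-[1,1'-biphenyl]-3-ol
Conditions: CBr4, PPh3, CH2Cl2, 0 °C; used at once
Reagents that add atoms: tetrabromomethane, BrC(Br)(Br)Br
Why: The Appel reaction converts the benzylic alcohol into the bromide under neutral conditions; the phenol is not substituted and the prenyl group sees no HBr.

Step 9
Reactants: 14 (aS)-2'-(bromomethyl)biaryl phenol
Product: 16 (9aS)-4,5,8-trimethoxy-9a-(3-methylbut-2-en-1-yl)-9,9a-dihydro-1H-fluoren-1-one, via potassium phenolate 15 (not isolated)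
Conditions: KOt-Bu (1.0 equiv), THF/t-BuOH, 0.005 M, 0 °C to rt
Reagents that add atoms: none
Why: KOt-Bu deprotonates the C7 phenol, and the ortho carbon C6 of phenolate 15 displaces the benzylic bromide at C16 in an intramolecular SN2 reaction. The closest known reaction type is the base-mediated intramolecular alkylative dearomatisation of phenols to cyclohexadienones. The closure is 5-exo-tet and forms the ring C6–C16–C17–C22–C11. O-Alkylation would need a four-atom bridge across meta positions of ring B and C8 cannot reach C16, so only intermolecular alkylation competes and is suppressed by high dilution. Because C6 already bears the prenyl group the product cannot return to a phenol and stays as the 2,4-dienone with C10 as its methyl enol ether. The new stereocentre C6 is controlled by the axis: in (aS)-14 the two rings are near perpendicular, the bromomethyl arm lies over one face of ring B only, the bond forms on that face and the prenyl group is pushed to the other, giving (S). The step needs a configurationally stable axis (four ortho substituents) and a temperature at or below ambient so that the 6-prenyl dienone does not undergo [3,3] shifts.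

Step 10
Reactants: 16 methyl dienol ether
Product: 17 (4aR,9aS)-5,8-dimethoxy-9a-(3-methylbut-2-en-1-yl)-4a,9-dihydro-1H-fluorene-1,4(9aH)-dione
Conditions: 1 M aq. HCl, THF, 0 °C to rt, under argon
Reagents that add atoms: water, O
Why: Enol ether hydrolysis (protonation at C11, hydration of the oxocarbenium ion, loss of methanol) gives the ene-1,4-dione; C11–H settles cis to the prenyl group because only the cis-fused hexahydrofluorene is free of strain and the centre is enolisable.

Step 11
Reactants: 18 propargyl alcohol
Product: 20 (Z)-3-iodo-2-methylprop-2-en-1-ol, via alkenylmagnesium alkoxide 19 (not isolated)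
Conditions: MeMgBr (2.5 equiv), CuI (10 mol %), THF, −10 °C to rt; then I2, −10 °C
Reagents that add atoms: methylmagnesium bromide, C[Mg]Br; iodine, II
Why: Copper-catalysed anti-carbomagnesiation of the propargylic alkoxide places methyl on the internal carbon and magnesium cis to the CH2O group in a chelate, and iodinolysis proceeds with retention to the (Z)-iodide.

Step 12
Reactants: 20 (Z)-3-iodo-2-methylprop-2-en-1-ol
Product: 23 (Z)-2-methyl-3-(trimethylsilyl)prop-2-en-1-ol, via dilithio alkoxide 21 (not isolated), via bis-silyl ether 22 (not isolated)
Conditions: t-BuLi (3.1 equiv), Et2O, −78 °C; Me3SiCl (2.3 equiv), −78 °C to rt; then K2CO3 (cat.), MeOH, 0 °C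
Reagents that add atoms: chlorotrimethylsilane, C[Si](C)(C)Cl
Why: Iodine–lithium exchange keeps the alkene geometry, silylation occurs at carbon and oxygen, and the labile O–Si bond is then cleaved selectively by methanolysis.

Step 13
Reactants: 23 (Z)-2-methyl-3-(trimethylsilyl)prop-2-en-1-ol
Product: 24 [(Z)-3-bromo-2-methylprop-1-en-1-yl]trimethylsilane
Conditions: CBr4, PPh3, CH2Cl2, 0 °C
Reagents that add atoms: tetrabromomethane, BrC(Br)(Br)Br
Why: Appel bromination of a primary allylic alcohol proceeds by direct substitution without allylic transposition or loss of alkene geometry.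

Step 14
Reactants: 17 cis-fused enedione; 24 silylated allylic bromide
Product: 25 (4aR,9aS)-5,8-dimethoxy-9a-(3-methylbut-2-en-1-yl)-4a-[(2Z)-2-methyl-3-(trimethylsilyl)prop-2-en-1-yl]-4a,9-dihydro-1H-fluorene-1,4(9aH)-dione
Conditions: K2CO3, DMF (degassed), 0 °C to rt
Reagents that add atoms: none
Why: SN2 alkylation of the stabilised α-aryl ketone enolate at C11 by the allylic bromide; C12 must enter cis to the prenyl group because a trans-fused benzo-hydrindane is highly strained, so C6 controls C11.

Step 15
Reactants: 25 C11-alkylated enedione
Product: 26 C16 acetate of 25 (fluorene position 9; both C16 epimers; C6 and C11 as in 25)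
Conditions: DDQ (1.3 equiv), AcOH/CH2Cl2, rt
Reagents that add atoms: acetic acid, CC(=O)O
Why: DDQ abstracts hydride from the only benzylic methylene, which is activated by the ortho methoxy group, and acetic acid captures the cation (benzylic acetoxylation of alkoxy-substituted alkylarenes); the allylic C–H bonds and the vinylsilane are much poorer hydride donors.

Step 16
Reactants: 26 benzylic acetate
Product: 27 C15–C16-bridged 6-prenyl-18,21-dimethoxy enedione (6S,11R,16R)
Conditions: Me3SiOTf (20 mol %), CH2Cl2, −78 to −40 °C
Reagents that add atoms: none
Why: Ionisation of the acetate gives an ortho-methoxy-stabilised benzylic cation that is captured by the vinylsilane at its silicon-bearing carbon C15 (vinylsilane-terminated cation cyclisation), and loss of silicon from the β-silyl cation fixes the alkene at C13=C15; C16 can only be approached from the face that carries C12, both acetate epimers converge, and the released silyl group regenerates the catalyst.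

Step 17
Reactants: 27 caged enedione
Product: 28 caged 7,10-dione (8,9-dihydro derivative of 27; 6S,11R,16R)
Conditions: Zn dust, AcOH, rt
Reagents that add atoms: none
Why: Dissolving-metal reduction of an ene-1,4-dione to the saturated 1,4-dione; isolated alkenes and aryl ethers are inert.

Step 18
Reactants: 28 caged 7,10-dione
Product: 29 18,21-di-O-methyl ether of the target (4S,6S,8R,11R,16R)
Conditions: Mn(OAc)3·2H2O (2.2 equiv), Cu(OAc)2·H2O (1 equiv), degassed AcOH, 80 °C
Reagents that add atoms: none
Why: Oxidative free-radical cyclisation of an unsaturated ketone: the enolate of C7 on trivalent manganese gives the C8 radical, which adds 5-exo to C4 of the axial prenyl group, and divalent copper oxidises the tertiary radical to the isopropenyl alkene; the chair-like transition state with the ring-B bonds axial places the CMe2 end exo and so sets C4, and C8 becomes a bridgehead that cannot enolise again.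

Step 19
Reactants: 29 target dimethyl ether
Product: 31 CNP0287617.1 (4S,6S,8R,11R,16R; target hydroquinone), via quinone 30 (not isolated)
Conditions: (NH4)2Ce(NO3)6 (2.5 equiv), MeCN/H2O, 0 °C; then aq. Na2S2O4, EtOAc, rt, under argon
Reagents that add atoms: water, O
Why: Oxidative demethylation of the 1,4-dimethoxyarene by tetravalent cerium gives the para-quinone, and dithionite reduces it to the hydroquinone; no Lewis acid touches the alkenes, and the bridgehead C16 prevents quinone methide formation.

## Compound list

1 | 3-bromo-4-methoxyphenol | COc1ccc(O)cc1Br | starting material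
2 | 2-bromo-1-methoxy-4-(methoxymethoxy)benzene | COCOc1ccc(OC)c(Br)c1 | intermediate
3 | prenyl bromide (1-bromo-3-methylbut-2-ene) | CC(C)=CCBr | starting material
4 | [2-bromo-3-methoxy-6-(methoxymethoxy)phenyl]lithium | [Li]c1c(OCOC)ccc(OC)c1Br | intermediate
5 | 2-bromo-1-methoxy-4-(methoxymethoxy)-3-(3-methylbut-2-en-1-yl)benzene | COCOc1ccc(OC)c(Br)c1CC=C(C)C | intermediate
6 | [6-methoxy-3-(methoxymethoxy)-2-(3-methylbut-2-en-1-yl)phenyl]lithium | [Li]c1c(OC)ccc(OCOC)c1CC=C(C)C | intermediate
7 | 2-[6-methoxy-3-(methoxymethoxy)-2-(3-methylbut-2-en-1-yl)phenyl]-4,4,5,5-tetramethyl-1,3,2-dioxaborolane | COCOc1ccc(OC)c(B2OC(C)(C)C(C)(C)O2)c1CC=C(C)C | intermediate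
8 | 1-bromo-2,5-dimethoxybenzene | COc1ccc(OC)c(Br)c1 | starting material
9 | (2-bromo-3,6-dimethoxyphenyl)lithium | [Li]c1c(Br)c(OC)ccc1OC | intermediate
10 | 2-bromo-3,6-dimethoxybenzaldehyde | O=Cc1c(Br)c(OC)ccc1OC | intermediate
11 | (aS)-3,6,6'-trimethoxy-3'-(methoxymethoxy)-2'-(3-methylbut-2-en-1-yl)-[1,1'-biphenyl]-2-carbaldehyde (axis not expressed in SMILES) | O=Cc1c(OC)ccc(OC)c1-c1c(OC)ccc(OCOC)c1CC=C(C)C | intermediate
12 | (aS)-3'-hydroxy-3,6,6'-trimethoxy-2'-(3-methylbut-2-en-1-yl)-[1,1'-biphenyl]-2-carbaldehyde (axis not expressed) | O=Cc1c(OC)ccc(OC)c1-c1c(OC)ccc(O)c1CC=C(C)C | intermediate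
13 | (aS)-2'-(hydroxymethyl)-3',6,6'-trimethoxy-2-(3-methylbut-2-en-1-yl)-[1,1'-biphenyl]-3-ol (axis not expressed) | OCc1c(OC)ccc(OC)c1-c1c(OC)ccc(O)c1CC=C(C)C | intermediate
14 | (aS)-2'-(bromomethyl)-3',6,6'-trimethoxy-2-(3-methylbut-2-en-1-yl)-[1,1'-biphenyl]-3-ol (axis not expressed) | BrCc1c(OC)ccc(OC)c1-c1c(OC)ccc(O)c1CC=C(C)C | intermediate
15 | potassium phenolate of 14 (aS) | [K+].[O-]c1ccc(OC)c(-c2c(CBr)c(OC)ccc2OC)c1CC=C(C)C | intermediate
16 | (9aS)-4,5,8-trimethoxy-9a-(3-methylbut-2-en-1-yl)-9,9a-dihydro-1H-fluoren-1-one | CC(C)=CC[C@@]12C(=O)C=CC(OC)=C1c1c(OC)ccc(OC)c1C2 | intermediate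
17 | (4aR,9aS)-5,8-dimethoxy-9a-(3-methylbut-2-en-1-yl)-4a,9-dihydro-1H-fluorene-1,4(9aH)-dione | CC(C)=CC[C@]12Cc3c(OC)ccc(OC)c3[C@H]1C(=O)C=CC2=O | intermediate
18 | propargyl alcohol (prop-2-yn-1-ol) | C#CCO | starting material
19 | bromomagnesium (Z)-3-(bromomagnesio)-2-methylprop-2-en-1-olate | Br[Mg]OC/C(C)=C\[Mg]Br | intermediate
20 | (Z)-3-iodo-2-methylprop-2-en-1-ol | OC/C(C)=C\I | intermediate
21 | lithium (Z)-3-lithio-2-methylprop-2-en-1-olate | [Li]OC/C(C)=C\[Li] | intermediate
22 | trimethyl{[(Z)-2-methyl-3-(trimethylsilyl)prop-2-en-1-yl]oxy}silane | C[Si](C)(C)OC/C(C)=C\[Si](C)(C)C | intermediate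
23 | (Z)-2-methyl-3-(trimethylsilyl)prop-2-en-1-ol | OC/C(C)=C\[Si](C)(C)C | intermediate
24 | [(Z)-3-bromo-2-methylprop-1-en-1-yl]trimethylsilane | BrC/C(C)=C\[Si](C)(C)C | intermediate
25 | (4aR,9aS)-5,8-dimethoxy-9a-(3-methylbut-2-en-1-yl)-4a-[(2Z)-2-methyl-3-(trimethylsilyl)prop-2-en-1-yl]-4a,9-dihydro-1H-fluorene-1,4(9aH)-dione | CC(C)=CC[C@]12Cc3c(OC)ccc(OC)c3[C@@]1(C/C(C)=C\[Si](C)(C)C)C(=O)C=CC2=O | intermediate
26 | C16 acetate of 25 (both C16 epimers; C6 and C11 as in 25) | CC(C)=CC[C@]12C(OC(C)=O)c3c(OC)ccc(OC)c3[C@@]1(C/C(C)=C\[Si](C)(C)C)C(=O)C=CC2=O | intermediate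
27 | C15–C16-bridged 6-prenyl-18,21-dimethoxy enedione (6S,11R,16R) | CC(C)=CC[C@@]23C(=O)C=CC(=O)[C@@]21CC(C)=C[C@@H]3c2c(OC)ccc(OC)c21 | intermediate
28 | caged 7,10-dione, 8,9-dihydro derivative of 27 (6S,11R,16R) | CC(C)=CC[C@@]23C(=O)CCC(=O)[C@@]21CC(C)=C[C@@H]3c2c(OC)ccc(OC)c21 | intermediate
29 | 18,21-di-O-methyl ether of the target (4S,6S,8R,11R,16R) | C=C(C)[C@H]1C[C@@]23C(=O)[C@@H]1CC(=O)[C@@]21CC(C)=C[C@@H]3c2c(OC)ccc(OC)c21 | intermediate
30 | ring A para-quinone of the target (stereocentres as in 29) | C=C(C)[C@H]1C[C@@]23C(=O)[C@@H]1CC(=O)[C@@]21CC(C)=C[C@@H]3C4=C1C(=O)C=CC4=O | intermediate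
31 | CNP0287617.1 (4S,6S,8R,11R,16R) | C=C(C)[C@H]1C[C@@]23C(=O)[C@@H]1CC(=O)[C@@]21CC(C)=C[C@@H]3c2c(O)ccc(O)c21 | target

## Step count and least certain steps

Total step count: 19. Longest linear sequence: 15 steps (steps 1, 2, 3, 5 to 10 and 14 to 19); steps 4 and 11 to 13 are side branches.

**Step 9 (key step).** The most likely failure is intermolecular O-alkylation and oligomerisation outrunning the 5-exo-tet attack of a fully substituted, prenyl-bearing carbon. Self-alkylation of the electron-rich bromide 14 before base is added is a related risk. Any erosion of axial purity upstream passes directly into C6. The fallback changes the mechanism from anionic to cationic. It sets out from alcohol 13: catalytic Bi(OTf)3 in (CF3)2CHOH/CH2Cl2 at 0 °C ionises the ortho-methoxybenzylic alcohol, the cation alkylates C6 in an ipso Friedel–Crafts-type dearomatisation on the same face, and loss of the phenolic proton gives dienone 16. The route is rejoined at 16 without any new compound.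

**Step 18.** Enolisation of C10 toward C9 competes with enolisation of C7 toward C8. The argument for C8 rests only on sterics: C10 sits beside the aryl carbon with its ortho methoxy group, and the axial C9 hydrogen is shielded by ring A. A C9 radical would close 6-exo onto the prenyl group to a bicyclo[2.2.2]octane isomer, and poor facial selectivity at C4 is a second risk. The fallback replaces enolisation under the oxidant by a preformed enol derivative. It sets out from 28: t-BuMe2SiOTf and Et3N give the C7 silyl enol ether F5, which is purified by chromatography so that regiochemistry is fixed before the radical is made. Oxidation of F5 with Cu(OTf)2 and Cu2O in MeCN (oxidative cyclisation of an unsaturated silyl enol ether) closes C4–C8 and gives the isopropenyl group, rejoining the route at 29.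

**Step 15.** Hydride abstraction from C16 may be too slow, because the arene is attached to an electron-poor enedione framework, or may be accompanied by allylic oxidation of the prenyl or silylallyl groups. The fallback uses the redox chemistry of ring A in place of an external hydride acceptor. It sets out from 25:
- (NH4)2Ce(NO3)6 converts ring A into the quinone F2.
- Catalytic Et3N tautomerises this alkylquinone to the ortho-quinone methide F3.
- The electrophilic C16 of F3 is captured by the vinylsilane, directly or through [4+2] addition and β-silyl elimination, to give the caged hydroquinone F4.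
- Methylation of F4 (MeI, K2CO3, acetone) rejoins the route at 27.

**Step 5.** Four ortho substituents make transmetalation and reductive elimination slow. Protodeboronation of the hindered boronate and insufficient enantioselectivity are the likely failures. The fallback replaces asymmetric catalysis by resolution. It sets out from 7 and 10: coupling with Pd(OAc)2 and the achiral biaryl phosphine SPhos gives the racemic biaryl aldehyde F1, and the atropisomers of F1 are separated by preparative chromatography on a chiral stationary phase. They cannot interconvert at ambient temperature. The (aS) antipode is compound 11, where the route is rejoined.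

## Further compounds

F0 | step 9 | none | none
F1 | step 5 | racemic 3,6,6'-trimethoxy-3'-(methoxymethoxy)-2'-(3-methylbut-2-en-1-yl)-[1,1'-biphenyl]-2-carbaldehyde | O=Cc1c(OC)ccc(OC)c1-c1c(OC)ccc(OCOC)c1CC=C(C)C
F2 | step 15 | ring A para-quinone of 25 | CC(C)=CC[C@]12CC3=C(C(=O)C=CC3=O)[C@@]1(C/C(C)=C\[Si](C)(C)C)C(=O)C=CC2=O
F3 | step 15 | ortho-quinone methide tautomer of F2 (C16=C17, C18 ketone, C21 hydroxyl) | CC(C)=CC[C@]12C=C3C(=O)C=CC(O)=C3[C@@]1(C/C(C)=C\[Si](C)(C)C)C(=O)C=CC2=O
F4 | step 15 | caged hydroquinone enedione (18,21-di-O-demethyl 27) | CC(C)=CC[C@@]23C(=O)C=CC(=O)[C@@]21CC(C)=C[C@@H]3c2c(O)ccc(O)c21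
F5 | step 18 | C7 tert-butyldimethylsilyl enol ether of 28 (C7=C8) | CC(C)=CC[C@@]23C(O[Si](C)(C)C(C)(C)C)=CCC(=O)[C@@]21CC(C)=C[C@@H]3c2c(OC)ccc(OC)c21
A1 | alternative 1 | bis(pinacolboryl) benzobicyclo[3.2.1]octadiene enedione | CC(C)=CC[C@@]23C(=O)C=CC(=O)[C@@]21CC(C)=C[C@@H]3c2c(B4OC(C)(C)C(C)(C)O4)ccc(B4OC(C)(C)C(C)(C)O4)c21
A2 | alternative 1 | bis(alkynylboronate) diyne with alkynes on C11 and C16 | CC(C)=CC[C@@]23C(=O)C=CC(=O)[C@@]2(C#CB4OC(C)(C)C(C)(C)O4)CC(C)=C[C@@H]3C#CB2OC(C)(C)C(C)(C)O2
A3 | alternative 1 | acetylene | C#C
A4 | alternative 2 | 8a-prenyl Wieland–Miescher ketone analogue | CC(C)=CC[C@@]12C(=O)CCCC1=CC(=O)CC2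
A5 | alternative 2 | 2-(3-methylbut-2-en-1-yl)-2-(3-oxobutyl)cyclohexane-1,3-dione | CC(C)=CCC1(CCC(C)=O)C(=O)CCCC1=O
A6 | alternative 3 | target skeleton with C10 dioxolane and ring A dimethyl ether | C=C(C)[C@H]1C[C@@]23C(=O)[C@@H]1CC4(OCCO4)[C@@]21CC(C)=C[C@@H]3c2c(OC)ccc(OC)c21
A7 | alternative 3 | caged 6-prenyl C7 ketone with C10 dioxolane | CC(C)=CC[C@@]23C(=O)CCC4(OCCO4)[C@@]21CC(C)=C[C@@H]3c2c(OC)ccc(OC)c21
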